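A direct plan would lengthen 1-tetracosanol A1 by two carbons. Oxidation would give tetracosanal A2 for an aldol addition of lithiated tert-butyl acetate A3 that would lead to racemic tert-butyl 3-hydroxyhexacosanoate A4 as the adduct. Dehydration (sulfonylation, then base) would give tert-butyl (E)-hexacos-2-enoate A5 and hydrogenation would give tert-butyl hexacosanoate A6 before acidolysis to hexacosanoic acid A7 and a closing acid-catalysed benzyl ester formation. Its weakest parts would be:
(a) the aldol addition with the dehydration and hydrogenation it entails: a C3 carbinol stereocentre, a leaving group and a C=C bond would be made only to be erased, four operations for two CH2 groups;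
(b) the tert-butyl ester detour, needed only because a benzyl ester would not survive the hydrogenation, which costs an unmasking and a re-esterification;
(c) the closing equilibrium esterification at reflux, run on the most advanced, waxy and least soluble material.

**Plan of the new route.** Only one C–C bond is cut: C9–C10 of the chain (C1 = ester carbonyl), after the C1–O ester bond has been traced back to sebacic acid (1) and benzyl alcohol (2). Half-ester 3 (C1–C9) and stearic acid (4, C10–C26) are joined as two primary radicals by mixed Kolbe electrolysis, a union of two carbons of like polarity. The enabling feature is the unbranched, heteroatom-free C2–C25 methylene chain: C9 and C10 are plain CH2 groups, and the only functional group, the C1 benzyl ester with its phenyl ring, is separated from C9 by the seven CH2 groups C2–C8. No ring is formed; the phenyl ring is bought with 2. No carbinol, alkene, sulfonate or temporary ester ever exists, and the ester is made on a commodity diacid, not on late material.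

Key step: step 2

Remark on the chemistry: the chain is numbered from the ester carbonyl carbon (C1) to the terminal methyl (C26); the target has no stereocentre, so no step needs stereocontrol.

Step 1
Reactants: 1 sebacic acid (decanedioic acid); 2 benzyl alcohol
Product: 3 monobenzyl sebacate (10-(benzyloxy)-10-oxodecanoic acid)
Conditions: 1 (2 equiv), BnOH (1 equiv), TsOH·H2O (2 mol%), toluene, reflux, Dean–Stark; cool, filter off excess 1; SiO2
Reagents that add atoms: none
Why: Fischer esterification with azeotropic removal of water; with the diacid in twofold excess the statistical mixture should hold mainly recovered 1 and half-ester 3 with little diester, 1 crystallises from cold toluene for reuse, and 3 is separated from the neutral diester as the acid.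

Step 2
Reactants: 3 monobenzyl sebacate; 4 stearic acid (octadecanoic acid)
Product: 9 benzyl hexacosanoate, via potassium 10-(benzyloxy)-10-oxodecanoate 5 (not isolated), via potassium stearate 6 (not isolated), via 9-(benzyloxy)-9-oxononyl radical 7 (not isolated), via heptadecyl radical 8 (not isolated)
Conditions: 4 (1 equiv), 3 (2 equiv), KOH (0.1 equiv per CO2H), MeOH/pyridine (4:1), undivided cell, smooth platinum anode and platinum cathode, 0.25 A cm−2, 50–55 °C, ca. 1.2 F per mol of CO2H, stopped while still weakly acidic; SiO2 (hexane, then hexane/EtOAc)
Reagents that add atoms: none
Why: Mixed (crossed) Kolbe electrolysis, the long-established anodic decarboxylative radical coupling of a fatty acid with a dicarboxylic acid half-ester: at the platinum anode the carboxylates 5 and 6 each lose one electron and CO2 to give the primary radicals 7 and 8 side by side in the adsorbed carboxylate layer, where they combine to form the C9–C10 bond, while hydrogen evolves at the cathode and regenerates the base. No ring is closed and no stereocentre is formed, so the selectivities needed are cross- against homo-coupling and radical against carbocation (Hofer–Moest) chemistry. The first is statistical and is steered by the twofold excess of 3, so that most radicals 8 should meet a radical 7; the two symmetrical by-products (a C34 alkane and a C18 dibenzyl diester) lie in polarity classes on either side of the mono-ester and are removed on a short silica column. The second is secured by the substrate: both radicals are unbranched primary alkyls with no α-substituent that could stabilise a cation, and smooth platinum, high current density and a weakly acidic, only partly neutralised electrolyte all favour dimerisation. The benzyl ester should survive because the carboxylate layer on platinum keeps the arene from the anode, because the ester carbonyl is separated from the radical centre C9 by seven CH2 groups, and because the bulk stays acidic enough to suppress methanolysis when the run is stopped before the acid is used up.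

**Compound list**

1 | sebacic acid (decanedioic acid) | OC(=O)CCCCCCCCC(=O)O | starting material
2 | benzyl alcohol | OCc1ccccc1 | starting material
3 | monobenzyl sebacate (10-(benzyloxy)-10-oxodecanoic acid) | OC(=O)CCCCCCCCC(=O)OCc1ccccc1 | intermediate
4 | stearic acid (octadecanoic acid) | CCCCCCCCCCCCCCCCCC(=O)O | starting material
5 | potassium 10-(benzyloxy)-10-oxodecanoate | [K+].[O-]C(=O)CCCCCCCCC(=O)OCc1ccccc1 | intermediate (not isolated)
6 | potassium stearate | CCCCCCCCCCCCCCCCCC(=O)[O-].[K+] | intermediate (not isolated)
7 | 9-(benzyloxy)-9-oxononyl radical | [CH2]CCCCCCCC(=O)OCc1ccccc1 | intermediate (not isolated)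
8 | heptadecyl radical | CCCCCCCCCCCCCCCC[CH2] | intermediate (not isolated)
9 | benzyl hexacosanoate | CCCCCCCCCCCCCCCCCCCCCCCCCC(=O)OCc1ccccc1 | target

Total step count: 2. Longest linear sequence: 2 steps (1 + 2 → 3 → 9).

**Steps most likely to fail** (the route has two steps, so the key step is entered twice, once for each of its two independent failure processes)

1. Step 2, passivation and loss of cross-coupling: a wax film of product and C34 alkane may coat the anode, raise the cell voltage and divert the current to homo-coupling and two-electron products. The fallback replaces the radical union by a polar copper-catalysed alkyl–alkyl coupling one bond further along (C10–C11). It sets out from 2: 10-bromodecanoic acid F1 would be esterified with 2 (TsOH·H2O cat., toluene, Dean–Stark) to benzyl 10-bromodecanoate F2 as the electrophile. 1-Bromohexadecane F3 would be converted with magnesium in THF into hexadecylmagnesium bromide F4 and this would be added slowly to F2 and Li2CuCl4 (3 mol%) in THF/NMP at −10 to 0 °C. The fallback comes back to the route at 9.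

2. Step 2, loss of the benzyl group: the benzyl ester may be methanolysed in the basic layer at the cathode, or attacked at the benzylic position at the anode, before coupling is complete. The fallback carries a matched methyl ester through the electrolysis and introduces the benzyl group afterwards. It sets out from 4: co-electrolysis of 4 with monomethyl sebacate F5 in the same cell should give methyl hexacosanoate F6 as the coupled ester. Transesterification of F6 with 2 (5 equiv, Ti(OiPr)4 5 mol%, toluene, reflux, methanol removed over molecular sieves) comes back to the route at 9.

3. Step 1, over-esterification and separation: the second carboxyl group may esterify as fast as the first, and the soap-like half-ester may resist clean separation from diacid and diester. The fallback makes the two chain ends different from the start, so no statistics are involved. It sets out from 2: undec-10-enoic acid F7 would be esterified with 2 (TsOH·H2O cat., toluene, Dean–Stark) to benzyl undec-10-enoate F8 as the alkene. Ozonolysis of F8 (O3, CH2Cl2, −78 °C, to the indicator end point; Me2S) should give benzyl 10-oxodecanoate F9 as the aldehyde. Pinnick oxidation of F9 (NaClO2, NaH2PO4, 2-methyl-2-butene, t-BuOH/H2O) comes back to the route at 3.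

**Further compounds**

F1 | step 2 | 10-bromodecanoic acid | OC(=O)CCCCCCCCCBr
F2 | step 2 | benzyl 10-bromodecanoate | BrCCCCCCCCCC(=O)OCc1ccccc1
F3 | step 2 | 1-bromohexadecane | CCCCCCCCCCCCCCCCBr
F4 | step 2 | hexadecylmagnesium bromide | CCCCCCCCCCCCCCCC[Mg]Br
F5 | step 2 | monomethyl sebacate (10-methoxy-10-oxodecanoic acid) | COC(=O)CCCCCCCCC(=O)O
F6 | step 2 | methyl hexacosanoate | CCCCCCCCCCCCCCCCCCCCCCCCCC(=O)OC
F7 | step 1 | undec-10-enoic acid | C=CCCCCCCCCC(=O)O
F8 | step 1 | benzyl undec-10-enoate | C=CCCCCCCCCC(=O)OCc1ccccc1
F9 | step 1 | benzyl 10-oxodecanoate | O=CCCCCCCCCC(=O)OCc1ccccc1
A1 | direct plan | 1-tetracosanol | CCCCCCCCCCCCCCCCCCCCCCCCO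
A2 | direct plan | tetracosanal | CCCCCCCCCCCCCCCCCCCCCCCC=O
A3 | direct plan | tert-butyl acetate | CC(=O)OC(C)(C)C
A4 | direct plan | tert-butyl 3-hydroxyhexacosanoate (racemic) | CCCCCCCCCCCCCCCCCCCCCCCC(O)CC(=O)OC(C)(C)C
A5 | direct plan | tert-butyl (E)-hexacos-2-enoate | CCCCCCCCCCCCCCCCCCCCCCC/C=C/C(=O)OC(C)(C)C
A6 | direct plan | tert-butyl hexacosanoate | CCCCCCCCCCCCCCCCCCCCCCCCCC(=O)OC(C)(C)C
A7 | direct plan | hexacosanoic acid | CCCCCCCCCCCCCCCCCCCCCCCCCC(=O)O
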